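A bench chemist charged the south-east run with partner at 1.05 equiv, more than the substrate, yet its target curve bends as if it were closing on a ceiling below the substrate charged.

| setting | south-east | flask |
|---|---|---|
| substrate | 0.10 M | 0.10 M |
| partner | 1.05 equiv | 1.05 equiv |
| precatalyst | 22 mol% | 15 mol% |
| remark | run made earlier |  |
| time |  | 10 min |

south-east run (percent of the substrate charged)

| time / s | substrate / % | target / % |
|---|---|---|
| 10.0 | 67.2 | 16.3 |
| 15.0 | 53.0 | 28.5 |
| 30.0 | 26.0 | 58.3 |
| 60.0 | 13.9 | 77.9 |

(scatter of a reading: 1 percentage point)

- at 10 min, what has stopped the reaction, if anything has (forward and back rates have come level / no working catalyst is left / the partner has run out first / all of the substrate has reacted / it is still moving)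
- share of the substrate used up at 10 min
- target at 10 min, in percent of the substrate charged
- catalyst intermediate A at 10 min, in percent of the substrate charged
- over-reaction product at 10 min, in percent of the substrate charged

- the reaction counts as stopped when no species that holds the substrate changes by six tenths of a point or more over the second half of the time
- what has gone from substrate into another species counts as reacted, even if it can come back
- no earlier run changes the charge of precatalyst; that part of a forecast is a guess

My supposition is that activating each precatalyst costs one partner. That leaves 83.0% of partner in the south-east run and 90.0% in the new flask, in percent of the substrate charged. I call this difference of charges the partner ceiling M. A ceiling approached in first order gives a straight line in the logarithm (base ten) of the distance to it; other approaches do not, so I use that form only as a trial on the south-east run: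

Distance to M: 0.0229 s⁻¹ over 15.0 s to 30.0 s, then 0.0228 s⁻¹ over 30.0 s to 60.0 s.

Distance to the full substrate charge: 0.0156 s⁻¹, then 0.00919 s⁻¹.

Over these two spans the slopes to M agree as read, with readings that scatter by 1 percentage point, while the other slope sags. The earlier span from 10.0 s to 15.0 s gives a lower slope to M, 0.0175 s⁻¹, so the trial proves nothing and M remains my supposition. At the later slope one decade takes 43.8 s in the south-east run, far less than 10 min. The slope at the new loading is a guess, but I expect the flask to exhaust its partner and stop, with target a little under 90.0%.

The forecast says it is still moving, with conversion 98%, target 93%, intermediate A 1.2% and over-reaction product 3%, on the grounds that “substrate and partner are nearly equimolar”. Its target stands above my M, and there we part.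

The flask gives: the partner has run out first, conversion 90.9%, target 85.1%, intermediate A 3.38%, over-reaction product 2.47%.

    partner + precatalyst → free catalyst + spent reagent (k = 3.80 M⁻¹ s⁻¹)
    substrate + free catalyst ⇌ catalyst intermediate A (K = 32.0 M⁻¹, k = 44.0 M⁻¹ s⁻¹)
    partner + target → over-reaction product (k = 0.0320 M⁻¹ s⁻¹)
    catalyst intermediate C → free catalyst + target (k = 0.380 s⁻¹)
    partner + catalyst intermediate A → catalyst intermediate B (k = 11.0 M⁻¹ s⁻¹)
    catalyst intermediate B → catalyst intermediate C (k = 0.450 s⁻¹)

Partner, the limiting reagent here, stands at 0% by 5.00 min. Each over-reaction product holds a second partner, so the flask's partner count is target plus twice over-reaction product, 90.0%, against M of 90.0%. The neighbouring flask with 6 mol% of precatalyst has M of 99.0%, and its count comes to 99.0%. That neighbour holds target 83.8% and over-reaction product 7.61%.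

The readings are simulated from invented constants, noise included.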